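**Plan**

- Numbering follows benzofuran: unprimed for the dihydrobenzofuran that carries the styryl group, primed for the other. All eight phenols travel as methyl ethers.
- Retrosynthesis: cut the stilbene bond C6–Cα (Heck), then C2–aryl and C3–C6' of the unprimed ring together, then C2'–aryl and C3'–aryl of the primed ring together in the same way.
- Enabling feature: in each ring the trans aryl groups on C2 and C3, between O1 and C3a, are what remains when a 4-oxyphenyl carbon (to C2) and an arene carbon (to C3) add to opposite faces of the C2=C3 bond of a flat benzofuran. Both rings therefore come from one C2-borylated 6-chloro-4-methoxybenzofuran.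
- Forward: the benzofuran is built (furan ring by Rössing cyclisation), borylated and converted in one batch into its ate complex with 4-methoxyphenyllithium. One portion is coupled with 3,5-dimethoxyphenyl triflate (primed ring), C6'–Cl becomes C6'–OTf, and a second portion is coupled with that triflate (unprimed ring). Neither coupling closes a ring.
- Stereochemistry: each coupling sets C2 and C3 at once (anti 1,2-shift from boron, retentive reductive elimination, π-face chosen by a chiral bisphosphine on palladium). Protodeboronation with retention keeps C2, the Heck reaction gives the E alkene, and BBr3 unmasks the phenols.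

Key step: step 12

Assumption: the sense of induction of the ferrocenyl bisphosphine on this new substrate class cannot be predicted, so (Sp,Sp)-MandyPhos is written as the working choice. The enantiomer that gives the (2S,3S) ring in step 8 is used again in step 12, because both rings have the same absolute sense.

**Step 1**
Reactants: 1 1-chloro-3,5-dimethoxybenzene
Product: 3 4-chloro-2,6-dimethoxybenzaldehyde, via (4-chloro-2,6-dimethoxyphenyl)lithium 2 (not isolated)
Conditions: n-BuLi, TMEDA, THF, −20 → 0 °C; DMF, 0 °C → rt; aq. HCl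
Reagents that add atoms: N,N-dimethylformamide, CN(C)C=O
Why: Directed ortho-metalation at the C–H flanked by both methoxy groups (the most acidic, doubly coordinated site) followed by formylation with DMF should put the aldehyde para to chlorine, and the low temperature avoids aryne formation from any ortho-chloro aryllithium.

**Step 2**
Reactants: 3 4-chloro-2,6-dimethoxybenzaldehyde
Product: 4 4-chloro-2-hydroxy-6-methoxybenzaldehyde
Conditions: BCl3 (1.1 equiv), CH2Cl2, −78 → 0 °C; then H2O
Reagents that add atoms: none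
Why: Chelation-controlled Lewis-acid demethylation, in which BCl3 bound to the aldehyde oxygen cleaves one ortho methyl ether through a six-membered chelate and the boron phenoxide so formed protects the second one.

**Step 3**
Reactants: 4 4-chloro-2-hydroxy-6-methoxybenzaldehyde
Product: 5 2-(5-chloro-2-formyl-3-methoxyphenoxy)acetic acid
Conditions: ClCH2CO2H, NaOH, H2O, reflux; then HCl
Reagents that add atoms: chloroacetic acid, OC(=O)CCl
Why: Williamson ether synthesis of the phenoxide with chloroacetate, the classical first stage of the Rössing benzofuran synthesis from a salicylaldehyde.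

**Step 4**
Reactants: 5 2-(5-chloro-2-formyl-3-methoxyphenoxy)acetic acid
Product: 6 6-chloro-4-methoxy-1-benzofuran
Conditions: NaOAc, Ac2O, AcOH, reflux
Reagents that add atoms: none
Why: Rössing (intramolecular Perkin-type) cyclisation, in which the mixed anhydride enolises, adds to the ortho aldehyde and the adduct loses water and CO2 to give the C2,C3-unsubstituted benzofuran.

**Step 5**
Reactants: 6 6-chloro-4-methoxy-1-benzofuran
Product: 8 2-(6-chloro-4-methoxy-1-benzofuran-2-yl)-4,4,5,5-tetramethyl-1,3,2-dioxaborolane, via (6-chloro-4-methoxy-1-benzofuran-2-yl)lithium 7 (not isolated)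
Conditions: n-BuLi, THF, −78 °C; i-PrOBpin, −78 °C → rt; HCl in Et2O
Reagents that add atoms: 2-isopropoxy-4,4,5,5-tetramethyl-1,3,2-dioxaborolane, CC(C)OB1OC(C)(C)C(C)(C)O1
Why: Lithiation–borylation at the furan C2–H, the most acidic position of a benzofuran, which n-BuLi removes at −78 °C without touching the aryl chloride.

**Step 6**
Reactants: 9 3,5-dimethoxyphenol
Product: 10 3,5-dimethoxyphenyl trifluoromethanesulfonate
Conditions: Tf2O, pyridine, CH2Cl2, 0 °C
Reagents that add atoms: trifluoromethanesulfonic anhydride, O=S(=O)(OS(=O)(=O)C(F)(F)F)C(F)(F)F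
Why: Standard O-triflation of a phenol, giving the halide-free aryl electrophile needed for a cationic arylpalladium species.

**Step 7**
Reactants: 8 2-(6-chloro-4-methoxy-1-benzofuran-2-yl)-4,4,5,5-tetramethyl-1,3,2-dioxaborolane; 11 4-bromoanisole
Product: 13 lithium (6-chloro-4-methoxy-1-benzofuran-2-yl)(4-methoxyphenyl)(pinacolato)borate, via (4-methoxyphenyl)lithium 12 (not isolated)
Conditions: 11 (1.05 equiv), n-BuLi (1.0 equiv), THF, −78 °C; then 8 (1.0 equiv), −78 °C → rt; volatiles removed in vacuo; solid triturated with pentane, dried and stored under argon at −20 °C (one batch, sized for steps 8 and 12)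
Reagents that add atoms: n-butyllithium, [Li]CCCC
Why: Bromine–lithium exchange followed by addition of the aryllithium to the vacant boron p orbital of the pinacol boronic ester (boronate ate-complex formation) should give the four-coordinate borate as a solid that keeps under inert gas, and evacuation plus the pentane wash remove 1-bromobutane and residual aryl bromide so that no halide source reaches the palladium steps.

**Step 8**
Reactants: 13 lithium (6-chloro-4-methoxy-1-benzofuran-2-yl)(4-methoxyphenyl)(pinacolato)borate; 10 3,5-dimethoxyphenyl trifluoromethanesulfonate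
Product: 14 2-[(2S,3S)-6-chloro-3-(3,5-dimethoxyphenyl)-4-methoxy-2-(4-methoxyphenyl)-2,3-dihydro-1-benzofuran-2-yl]-4,4,5,5-tetramethyl-1,3,2-dioxaborolane (aryl groups on C2 and C3 trans; Bpin cis to the C3 aryl)
Conditions: 10 (1.1 equiv), Pd(OAc)2 (cat.), (Sp,Sp)-MandyPhos (cat.), THF, 60 °C
Reagents that add atoms: none
Why: Proposed new method: the cationic arylpalladium(II) from triflate 10 should bind the electron-rich C2=C3 bond of the four-coordinate boronate 13 and induce an anti 1,2-shift of the anisyl group from boron to C2, after which retentive C(sp2)–C(sp3) reductive elimination at C3 (no β-hydrogen available) gives the trans-2,3-diaryl ring with C3 set by the ligand-controlled π-face and C2 by the anti geometry; the closest known reaction types are the enantioselective palladium-catalysed conjunctive cross-coupling of alkenylboron ate complexes with aryl triflates and the dearomative three-component coupling of indol-2-yl boronates with π-allylpalladium electrophiles.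

**Step 9**
Reactants: 14 2-[(2S,3S)-6-chloro-3-(3,5-dimethoxyphenyl)-4-methoxy-2-(4-methoxyphenyl)-2,3-dihydro-1-benzofuran-2-yl]-4,4,5,5-tetramethyl-1,3,2-dioxaborolane
Product: 15 (2S,3S)-6-chloro-3-(3,5-dimethoxyphenyl)-4-methoxy-2-(4-methoxyphenyl)-2,3-dihydro-1-benzofuran
Conditions: TBAF·3H2O, toluene, 45 °C
Reagents that add atoms: none
Why: Fluoride/water-promoted protodeboronation of a tertiary benzylic pinacol boronate proceeds with retention, so hydrogen takes the place of boron on the face syn to the C3 aryl group and the two aryl groups stay trans, which is also the thermodynamically preferred arrangement.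

**Step 10**
Reactants: 15 (2S,3S)-6-chloro-3-(3,5-dimethoxyphenyl)-4-methoxy-2-(4-methoxyphenyl)-2,3-dihydro-1-benzofuran
Product: 16 (2S,3S)-3-(3,5-dimethoxyphenyl)-4-methoxy-2-(4-methoxyphenyl)-2,3-dihydro-1-benzofuran-6-ol
Conditions: Pd2(dba)3 (cat.), t-BuXPhos (cat.), KOH, 1,4-dioxane/H2O, 100 °C; then aq. HCl
Reagents that add atoms: potassium hydroxide, [K+].[OH-]
Why: Buchwald-type palladium-catalysed hydroxylation of an aryl chloride with a bulky biarylphosphine, under which the methyl ethers and the two ring stereocentres are inert.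

**Step 11**
Reactants: 16 (2S,3S)-3-(3,5-dimethoxyphenyl)-4-methoxy-2-(4-methoxyphenyl)-2,3-dihydro-1-benzofuran-6-ol
Product: 17 (2S,3S)-3-(3,5-dimethoxyphenyl)-4-methoxy-2-(4-methoxyphenyl)-2,3-dihydro-1-benzofuran-6-yl trifluoromethanesulfonate
Conditions: Tf2O, pyridine, CH2Cl2, 0 °C
Reagents that add atoms: trifluoromethanesulfonic anhydride, O=S(=O)(OS(=O)(=O)C(F)(F)F)C(F)(F)F
Why: Standard O-triflation of a phenol, which turns C6' into the halide-free electrophilic site for the second coupling.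

**Step 12**
Reactants: 13 lithium (6-chloro-4-methoxy-1-benzofuran-2-yl)(4-methoxyphenyl)(pinacolato)borate; 17 (2S,3S)-3-(3,5-dimethoxyphenyl)-4-methoxy-2-(4-methoxyphenyl)-2,3-dihydro-1-benzofuran-6-yl trifluoromethanesulfonate
Product: 18 2-[(2S,3S)-6-chloro-3-[(2S,3S)-3-(3,5-dimethoxyphenyl)-4-methoxy-2-(4-methoxyphenyl)-2,3-dihydro-1-benzofuran-6-yl]-4-methoxy-2-(4-methoxyphenyl)-2,3-dihydro-1-benzofuran-2-yl]-4,4,5,5-tetramethyl-1,3,2-dioxaborolane (aryl groups on C2 and C3 trans; Bpin cis to the C6' arene)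
Conditions: 17 (limiting), 13 (1.3 equiv, from the batch of step 7), Pd(OAc)2 (cat.), (Sp,Sp)-MandyPhos (cat., same enantiomer as in step 8), THF, 60 °C
Reagents that add atoms: none
Why: Proposed new method: the cationic arylpalladium(II) formed from triflate 17 and the ferrocenyl bisphosphine should bind the electron-rich C2=C3 bond of the preformed ate complex 13 and, acting as a π-acid, trigger a 1,2-shift of the anisyl group from boron to C2 on the face opposite to palladium; the C3–palladium alkyl so formed has no β-hydrogen and undergoes C(sp2)–C(sp3) reductive elimination with retention, so C2–anisyl and C3–C6' form anti and the furan ring is dearomatised. The closest known reaction types are the enantioselective palladium-catalysed conjunctive cross-coupling of alkenylboron ate complexes with aryl triflates and the dearomative three-component coupling of indol-2-yl boronates with π-allylpalladium electrophiles. No ring closes, since the existing furan ring is only brought to the dihydrofuran level. C3 is set by the π-face that the chiral ligand lets palladium occupy, and C2 follows from the anti geometry of the shift, which makes the two aryl groups trans and leaves boron cis to the C6' arene. The step needs the metallate shift to outrun boron-to-palladium transmetallation (no base, halide or Pd–O–B bridge is present and boron is fully substituted), triflate-over-chloride oxidative addition (bisphosphine-ligated Pd(0) at 60 °C should leave the C6–Cl bond alone) and ligand-over-substrate facial control (the C2' and C3' centres of 17 lie four bonds from the reacting C6'). Regiochemistry is fixed by the substrate, because boron sits on C2, the shift can only end there and palladium takes the nucleophilic C3.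

**Step 13**
Reactants: 18 2-[(2S,3S)-6-chloro-3-[(2S,3S)-3-(3,5-dimethoxyphenyl)-4-methoxy-2-(4-methoxyphenyl)-2,3-dihydro-1-benzofuran-6-yl]-4-methoxy-2-(4-methoxyphenyl)-2,3-dihydro-1-benzofuran-2-yl]-4,4,5,5-tetramethyl-1,3,2-dioxaborolane
Product: 19 (2S,3S)-6-chloro-3-[(2S,3S)-3-(3,5-dimethoxyphenyl)-4-methoxy-2-(4-methoxyphenyl)-2,3-dihydro-1-benzofuran-6-yl]-4-methoxy-2-(4-methoxyphenyl)-2,3-dihydro-1-benzofuran
Conditions: TBAF·3H2O, toluene, 45 °C
Reagents that add atoms: none
Why: Stereoretentive fluoride/water-promoted protodeboronation of a tertiary benzylic boronic ester, as in step 9, so C2 keeps its configuration and the anisyl group stays trans to the C6' arene.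

**Step 14**
Reactants: 19 (2S,3S)-6-chloro-3-[(2S,3S)-3-(3,5-dimethoxyphenyl)-4-methoxy-2-(4-methoxyphenyl)-2,3-dihydro-1-benzofuran-6-yl]-4-methoxy-2-(4-methoxyphenyl)-2,3-dihydro-1-benzofuran; 20 2,4-dimethoxystyrene
Product: 21 (2S,3S)-6-[(E)-2-(2,4-dimethoxyphenyl)ethenyl]-3-[(2S,3S)-3-(3,5-dimethoxyphenyl)-4-methoxy-2-(4-methoxyphenyl)-2,3-dihydro-1-benzofuran-6-yl]-4-methoxy-2-(4-methoxyphenyl)-2,3-dihydro-1-benzofuran
Conditions: Pd2(dba)3 (cat.), P(t-Bu)3 (cat.), Cy2NMe, 1,4-dioxane, 110 °C
Reagents that add atoms: none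
Why: Mizoroki–Heck reaction of an unactivated aryl chloride under Pd/P(t-Bu)3/Cy2NMe conditions, in which syn insertion at the terminal alkene carbon and syn β-hydride elimination give the E stilbene.

**Step 15**
Reactants: 21 (2S,3S)-6-[(E)-2-(2,4-dimethoxyphenyl)ethenyl]-3-[(2S,3S)-3-(3,5-dimethoxyphenyl)-4-methoxy-2-(4-methoxyphenyl)-2,3-dihydro-1-benzofuran-6-yl]-4-methoxy-2-(4-methoxyphenyl)-2,3-dihydro-1-benzofuran
Product: 22 4-[(E)-2-[(2S,3S)-3-[(2S,3S)-3-(3,5-dihydroxyphenyl)-4-hydroxy-2-(4-hydroxyphenyl)-2,3-dihydro-1-benzofuran-6-yl]-4-hydroxy-2-(4-hydroxyphenyl)-2,3-dihydro-1-benzofuran-6-yl]ethenyl]benzene-1,3-diol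
Conditions: BBr3 (excess), CH2Cl2, −78 °C → rt; MeOH, then H2O
Reagents that add atoms: none
Why: Lewis-acid cleavage of the eight aryl methyl ethers with BBr3, the usual last step for permethylated stilbenoid oligomers, in which the trans-2,3-diaryl dihydrobenzofurans are the thermodynamic isomers and should keep their configuration.

**Compound list**

1 | 1-chloro-3,5-dimethoxybenzene | COc1cc(Cl)cc(OC)c1 | starting material
2 | (4-chloro-2,6-dimethoxyphenyl)lithium | COc1cc(Cl)cc(OC)c1[Li] | intermediate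
3 | 4-chloro-2,6-dimethoxybenzaldehyde | COc1cc(Cl)cc(OC)c1C=O | intermediate
4 | 4-chloro-2-hydroxy-6-methoxybenzaldehyde | COc1cc(Cl)cc(O)c1C=O | intermediate
5 | 2-(5-chloro-2-formyl-3-methoxyphenoxy)acetic acid | COc1cc(Cl)cc(OCC(=O)O)c1C=O | intermediate
6 | 6-chloro-4-methoxy-1-benzofuran | COc1cc(Cl)cc2occc12 | intermediate
7 | (6-chloro-4-methoxy-1-benzofuran-2-yl)lithium | COc1cc(Cl)cc2oc([Li])cc12 | intermediate
8 | 2-(6-chloro-4-methoxy-1-benzofuran-2-yl)-4,4,5,5-tetramethyl-1,3,2-dioxaborolane | COc1cc(Cl)cc2oc(B3OC(C)(C)C(C)(C)O3)cc12 | intermediate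
9 | 3,5-dimethoxyphenol | COc1cc(O)cc(OC)c1 | starting material
10 | 3,5-dimethoxyphenyl trifluoromethanesulfonate | COc1cc(OC)cc(OS(=O)(=O)C(F)(F)F)c1 | intermediate
11 | 4-bromoanisole | COc1ccc(Br)cc1 | starting material
12 | (4-methoxyphenyl)lithium | COc1ccc([Li])cc1 | intermediate
13 | lithium (6-chloro-4-methoxy-1-benzofuran-2-yl)(4-methoxyphenyl)(pinacolato)borate | [Li+].COc1ccc(cc1)[B-]1(OC(C)(C)C(C)(C)O1)c1cc2c(OC)cc(Cl)cc2o1 | intermediate
14 | 2-[(2S,3S)-6-chloro-3-(3,5-dimethoxyphenyl)-4-methoxy-2-(4-methoxyphenyl)-2,3-dihydro-1-benzofuran-2-yl]-4,4,5,5-tetramethyl-1,3,2-dioxaborolane | COc1ccc([C@@]2(B3OC(C)(C)C(C)(C)O3)Oc3cc(Cl)cc(OC)c3[C@@H]2c2cc(OC)cc(OC)c2)cc1 | intermediate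
15 | (2S,3S)-6-chloro-3-(3,5-dimethoxyphenyl)-4-methoxy-2-(4-methoxyphenyl)-2,3-dihydro-1-benzofuran | COc1ccc([C@H]2Oc3cc(Cl)cc(OC)c3[C@@H]2c2cc(OC)cc(OC)c2)cc1 | intermediate
16 | (2S,3S)-3-(3,5-dimethoxyphenyl)-4-methoxy-2-(4-methoxyphenyl)-2,3-dihydro-1-benzofuran-6-ol | COc1ccc([C@H]2Oc3cc(O)cc(OC)c3[C@@H]2c2cc(OC)cc(OC)c2)cc1 | intermediate
17 | (2S,3S)-3-(3,5-dimethoxyphenyl)-4-methoxy-2-(4-methoxyphenyl)-2,3-dihydro-1-benzofuran-6-yl trifluoromethanesulfonate | COc1ccc([C@H]2Oc3cc(OS(=O)(=O)C(F)(F)F)cc(OC)c3[C@@H]2c2cc(OC)cc(OC)c2)cc1 | intermediate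
18 | 2-[(2S,3S)-6-chloro-3-[(2S,3S)-3-(3,5-dimethoxyphenyl)-4-methoxy-2-(4-methoxyphenyl)-2,3-dihydro-1-benzofuran-6-yl]-4-methoxy-2-(4-methoxyphenyl)-2,3-dihydro-1-benzofuran-2-yl]-4,4,5,5-tetramethyl-1,3,2-dioxaborolane | COc1ccc([C@@]2(B3OC(C)(C)C(C)(C)O3)Oc3cc(Cl)cc(OC)c3[C@@H]2c2cc(OC)c3c(c2)O[C@H](c2ccc(OC)cc2)[C@H]3c2cc(OC)cc(OC)c2)cc1 | intermediate
19 | (2S,3S)-6-chloro-3-[(2S,3S)-3-(3,5-dimethoxyphenyl)-4-methoxy-2-(4-methoxyphenyl)-2,3-dihydro-1-benzofuran-6-yl]-4-methoxy-2-(4-methoxyphenyl)-2,3-dihydro-1-benzofuran | COc1ccc([C@H]2Oc3cc(Cl)cc(OC)c3[C@@H]2c2cc(OC)c3c(c2)O[C@H](c2ccc(OC)cc2)[C@H]3c2cc(OC)cc(OC)c2)cc1 | intermediate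
20 | 2,4-dimethoxystyrene | C=Cc1ccc(OC)cc1OC | starting material
21 | (2S,3S)-6-[(E)-2-(2,4-dimethoxyphenyl)ethenyl]-3-[(2S,3S)-3-(3,5-dimethoxyphenyl)-4-methoxy-2-(4-methoxyphenyl)-2,3-dihydro-1-benzofuran-6-yl]-4-methoxy-2-(4-methoxyphenyl)-2,3-dihydro-1-benzofuran | COc1ccc([C@H]2Oc3cc(/C=C/c4ccc(OC)cc4OC)cc(OC)c3[C@@H]2c2cc(OC)c3c(c2)O[C@H](c2ccc(OC)cc2)[C@H]3c2cc(OC)cc(OC)c2)cc1 | intermediate
22 | 4-[(E)-2-[(2S,3S)-3-[(2S,3S)-3-(3,5-dihydroxyphenyl)-4-hydroxy-2-(4-hydroxyphenyl)-2,3-dihydro-1-benzofuran-6-yl]-4-hydroxy-2-(4-hydroxyphenyl)-2,3-dihydro-1-benzofuran-6-yl]ethenyl]benzene-1,3-diol | Oc1ccc([C@H]2Oc3cc(/C=C/c4ccc(O)cc4O)cc(O)c3[C@@H]2c2cc(O)c3c(c2)O[C@H](c2ccc(O)cc2)[C@H]3c2cc(O)cc(O)c2)cc1 | target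

**Step count**

Total: 15 steps. Longest linear sequence: 14 steps (steps 1–5 and 7–15, from 1 to 22). Step 6 is the only side branch, and the single batch of ate complex 13 from step 7 is drawn on in steps 8 and 12.

**Steps most likely to fail**

1. Step 12 (Proposed new method). What may go wrong: transfer of the benzofuranyl or anisyl group from boron to palladium may outrun π-activation, so that plain cross-coupling replaces the 1,2-shift; the bulky triflate may also erode the facial control of the ligand. The fallback uses known chemistry, sets out from 4 and 17 and returns at 19; it closes the unprimed ring by a rhodium-carbene C–H insertion instead of arylating a benzofuran. Phenol 4 is alkylated with 4-methoxybenzyl chloride (K2CO3, DMF) to 4-chloro-2-methoxy-6-[(4-methoxyphenyl)methoxy]benzaldehyde F1. Triflate 17 is converted by Miyaura borylation (B2pin2, Pd(dppf)Cl2, KOAc, dioxane) into the primed-ring arylboronic pinacol ester F2. Rhodium-catalysed 1,2-addition of F2 to F1 should give the diarylmethanol F3 as both carbinol epimers, which MnO2 oxidises to the diaryl ketone F4. Condensation with hydrazine gives the hydrazone F5, and MnO2 oxidises it to the diaryldiazomethane F6, which is used without isolation. A chiral dirhodium tetracarboxylate of the Rh2(PTAD)4 type (enantiomer chosen for 3S) then effects insertion into the benzylic C–H bond of the 4-methoxybenzyl ether and should give the cis-2,3-diaryl dihydrobenzofuran F7, with C3 set by the catalyst. Trifluoroacetic acid in CH2Cl2 epimerises C2 through reversible ionisation of the anisyl-stabilised benzylic C–O bond and leads to the trans compound 19.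

2. Step 8 (Proposed new method). What may go wrong: the same competition between transmetallation and the metallate shift, inhibition of the cationic palladium by traces of halide carried over with the ate complex, or low enantioselectivity on this first use of the ligand. The fallback uses known chemistry, sets out from 4 and returns at 15. 3,5-Dimethoxyphenylmagnesium bromide (excess) adds to 4 to give the racemic benzhydrol phenol F8, and MnO2 oxidises it to the 2-hydroxybenzophenone F9. Alkylation with 4-methoxybenzyl chloride (K2CO3, DMF) gives the 4-methoxybenzyl ether ketone F10, and hydrazine converts it into the hydrazone F11. MnO2 gives the diaryldiazomethane F12, used without isolation, and the chiral dirhodium carboxylate closes it by benzylic C–H insertion to the cis dihydrobenzofuran F13. Acid-mediated epimerisation at C2 (TFA, CH2Cl2) then gives 15.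

3. Step 15. What may go wrong: during cleavage of eight methyl ethers the acid formed may protonate the very electron-rich 2,4-dioxygenated stilbene and ionise the benzylic C2–O bonds, leading to oligomerisation or ring opening. The fallback sets out from 19 and returns at 22; it removes the methyl ethers before the stilbene exists and introduces the alkene with fluoride-labile groups. BBr3 converts 19 into the hexaphenol chloride F14, which is silylated (TBSCl, imidazole, DMF) to the hexakis-TBS ether F15. Commercial 2,4-dihydroxybenzaldehyde is silylated to 2,4-bis(tert-butyldimethylsilyloxy)benzaldehyde F16 and methylenated (Ph3P=CH2, THF) to 2,4-bis(tert-butyldimethylsilyloxy)styrene F17. Heck coupling of F15 with F17 under the conditions of step 14 should give the octakis-TBS stilbene F18, and buffered TBAF (AcOH, THF, 0 °C) releases 22 without exposure to acid.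

**Further compounds**

F1 | step 12 | 4-chloro-2-methoxy-6-[(4-methoxyphenyl)methoxy]benzaldehyde | COc1ccc(COc2cc(Cl)cc(OC)c2C=O)cc1
F2 | step 12 | 2-[(2S,3S)-3-(3,5-dimethoxyphenyl)-4-methoxy-2-(4-methoxyphenyl)-2,3-dihydro-1-benzofuran-6-yl]-4,4,5,5-tetramethyl-1,3,2-dioxaborolane | COc1ccc([C@H]2Oc3cc(B4OC(C)(C)C(C)(C)O4)cc(OC)c3[C@@H]2c2cc(OC)cc(OC)c2)cc1
F3 | step 12 | {4-chloro-2-methoxy-6-[(4-methoxyphenyl)methoxy]phenyl}[(2S,3S)-3-(3,5-dimethoxyphenyl)-4-methoxy-2-(4-methoxyphenyl)-2,3-dihydro-1-benzofuran-6-yl]methanol (both carbinol epimers) | COc1ccc(COc2cc(Cl)cc(OC)c2C(O)c2cc(OC)c3c(c2)O[C@H](c2ccc(OC)cc2)[C@H]3c2cc(OC)cc(OC)c2)cc1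
F4 | step 12 | {4-chloro-2-methoxy-6-[(4-methoxyphenyl)methoxy]phenyl}[(2S,3S)-3-(3,5-dimethoxyphenyl)-4-methoxy-2-(4-methoxyphenyl)-2,3-dihydro-1-benzofuran-6-yl]methanone | COc1ccc(COc2cc(Cl)cc(OC)c2C(=O)c2cc(OC)c3c(c2)O[C@H](c2ccc(OC)cc2)[C@H]3c2cc(OC)cc(OC)c2)cc1
F5 | step 12 | hydrazone of ketone F4 (E/Z mixture) | COc1ccc(COc2cc(Cl)cc(OC)c2C(=NN)c2cc(OC)c3c(c2)O[C@H](c2ccc(OC)cc2)[C@H]3c2cc(OC)cc(OC)c2)cc1
F6 | step 12 | (2S,3S)-6-[{4-chloro-2-methoxy-6-[(4-methoxyphenyl)methoxy]phenyl}(diazo)methyl]-3-(3,5-dimethoxyphenyl)-4-methoxy-2-(4-methoxyphenyl)-2,3-dihydro-1-benzofuran | COc1ccc(COc2cc(Cl)cc(OC)c2C(=[N+]=[N-])c2cc(OC)c3c(c2)O[C@H](c2ccc(OC)cc2)[C@H]3c2cc(OC)cc(OC)c2)cc1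
F7 | step 12 | (2R,3S)-6-chloro-3-[(2S,3S)-3-(3,5-dimethoxyphenyl)-4-methoxy-2-(4-methoxyphenyl)-2,3-dihydro-1-benzofuran-6-yl]-4-methoxy-2-(4-methoxyphenyl)-2,3-dihydro-1-benzofuran (cis in the unprimed ring) | COc1ccc([C@@H]2Oc3cc(Cl)cc(OC)c3[C@@H]2c2cc(OC)c3c(c2)O[C@H](c2ccc(OC)cc2)[C@H]3c2cc(OC)cc(OC)c2)cc1
F8 | step 8 | 5-chloro-2-[(3,5-dimethoxyphenyl)(hydroxy)methyl]-3-methoxyphenol (racemic) | COc1cc(OC)cc(c1)C(O)c1c(O)cc(Cl)cc1OC
F9 | step 8 | (4-chloro-2-hydroxy-6-methoxyphenyl)(3,5-dimethoxyphenyl)methanone | COc1cc(OC)cc(c1)C(=O)c1c(O)cc(Cl)cc1OC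
F10 | step 8 | {4-chloro-2-methoxy-6-[(4-methoxyphenyl)methoxy]phenyl}(3,5-dimethoxyphenyl)methanone | COc1ccc(COc2cc(Cl)cc(OC)c2C(=O)c2cc(OC)cc(OC)c2)cc1
F11 | step 8 | hydrazone of ketone F10 (E/Z mixture) | COc1ccc(COc2cc(Cl)cc(OC)c2C(=NN)c2cc(OC)cc(OC)c2)cc1
F12 | step 8 | 5-chloro-2-[diazo(3,5-dimethoxyphenyl)methyl]-1-methoxy-3-[(4-methoxyphenyl)methoxy]benzene | COc1ccc(COc2cc(Cl)cc(OC)c2C(=[N+]=[N-])c2cc(OC)cc(OC)c2)cc1
F13 | step 8 | (2R,3S)-6-chloro-3-(3,5-dimethoxyphenyl)-4-methoxy-2-(4-methoxyphenyl)-2,3-dihydro-1-benzofuran (cis) | COc1ccc([C@@H]2Oc3cc(Cl)cc(OC)c3[C@@H]2c2cc(OC)cc(OC)c2)cc1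
F14 | step 15 | (2S,3S)-6-chloro-3-[(2S,3S)-3-(3,5-dihydroxyphenyl)-4-hydroxy-2-(4-hydroxyphenyl)-2,3-dihydro-1-benzofuran-6-yl]-2-(4-hydroxyphenyl)-2,3-dihydro-1-benzofuran-4-ol | Oc1ccc([C@H]2Oc3cc(Cl)cc(O)c3[C@@H]2c2cc(O)c3c(c2)O[C@H](c2ccc(O)cc2)[C@H]3c2cc(O)cc(O)c2)cc1
F15 | step 15 | hexakis(tert-butyldimethylsilyl) ether of F14 | CC(C)(C)[Si](C)(C)Oc1ccc([C@H]2Oc3cc(Cl)cc(O[Si](C)(C)C(C)(C)C)c3[C@@H]2c2cc(O[Si](C)(C)C(C)(C)C)c3c(c2)O[C@H](c2ccc(O[Si](C)(C)C(C)(C)C)cc2)[C@H]3c2cc(O[Si](C)(C)C(C)(C)C)cc(O[Si](C)(C)C(C)(C)C)c2)cc1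
F16 | step 15 | 2,4-bis(tert-butyldimethylsilyloxy)benzaldehyde | CC(C)(C)[Si](C)(C)Oc1ccc(C=O)c(O[Si](C)(C)C(C)(C)C)c1
F17 | step 15 | 2,4-bis(tert-butyldimethylsilyloxy)styrene | C=Cc1ccc(O[Si](C)(C)C(C)(C)C)cc1O[Si](C)(C)C(C)(C)C
F18 | step 15 | octakis(tert-butyldimethylsilyl) ether of 22 | CC(C)(C)[Si](C)(C)Oc1ccc([C@H]2Oc3cc(/C=C/c4ccc(O[Si](C)(C)C(C)(C)C)cc4O[Si](C)(C)C(C)(C)C)cc(O[Si](C)(C)C(C)(C)C)c3[C@@H]2c2cc(O[Si](C)(C)C(C)(C)C)c3c(c2)O[C@H](c2ccc(O[Si](C)(C)C(C)(C)C)cc2)[C@H]3c2cc(O[Si](C)(C)C(C)(C)C)cc(O[Si](C)(C)C(C)(C)C)c2)cc1
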